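**Plan**
1. After functional-group adjustment (C2/C2′ ketones from carbinols, both nitrogens from C6/C6′ lactams), the 16-membered ring (C9, C9a, C1 of each quinolizidinone plus two (CH2)5 bridges) is cut at its two symmetry-equivalent CH2–CH2 bonds, each between the second and third bridge carbon counted from C9. This halves the target into one quinolizidine-2,6-dione with an (E)-2-iodoethenyl group on C9 and an allyl group on C1.
2. In that monomer, ring A is cut at C1–C2 (Dieckmann) and N–C4 (aza-Michael). Ring B (δ-lactam) goes back by Beckmann ring expansion to a trans-2,3-disubstituted cyclopentanone, made by three-component coupling on (R)-4-silyloxycyclopentenone.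
3. Forward order: cyclopentanone, ring B lactam, ring A, head-to-tail B-alkyl Suzuki–Miyaura cyclodimerisation (both bridges and the macrocycle at once), then hydrogenation, LiAlH4 and Swern oxidation.
4. Stereochemistry: C9 from conjugate addition anti to the silyloxy group of the (R)-enone; C9a from trans enolate alkylation, carried through the stereoretentive Beckmann migration; C1 and C3 by equilibration α to the ketone; the homochiral (not meso) pairing follows from dimerising a single enantiomer.
5. Enabling feature: the C2 axis makes the two C9–(CH2)5–C1′ bridges one and the same bond-forming problem. The E-iodoalkene on C9 cannot reach the borane on C1 of its own unit (that would put an E alkene in an eight-membered ring through C9–C9a–C1), so only head-to-tail pairing can close a ring.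

Key step: step 10

Remark on the chemistry (assumption): with C9 and C9a fixed, the target arrangement at C1 and C3 (C3 methyl equatorial, C1 chain axial and anti to H-9a, which avoids a syn-pentane clash with the equatorial C9 chain) is taken as the thermodynamic one, so these two centres are set by enolate equilibration.

Step 1
Reactants: 1 (4R)-4-(tert-butyldimethylsilyloxy)cyclopent-2-en-1-one; 2 (E)-(2-bromoethenyl)trimethylsilane; 3 prop-2-enyl bromoacetate
Product: 6 prop-2-enyl 2-[(1R,2S,3R)-3-(tert-butyldimethylsilyloxy)-5-oxo-2-[(E)-2-(trimethylsilyl)ethenyl]cyclopentyl]acetate (all-trans), via alkenyllithium 4 (not isolated), via zincate enolate 5 (not isolated)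
Conditions: 2, t-BuLi (2 equiv), Et2O, −78 °C; Me2Zn, THF, −78 °C; 1, −78 °C; HMPA, 3, −78 → −40 °C; aq. NH4Cl
Reagents that add atoms: none
Why: Three-component coupling (conjugate addition then enolate alkylation): the alkenyl(dimethyl)zincate should transfer its alkenyl group to the enone β-carbon anti to the silyloxy group, and the zinc enolate should be alkylated by the reactive α-bromo ester anti to the new β-substituent before it can equilibrate, giving the all-trans ketone.

Step 2
Reactants: 6 prop-2-enyl 2-[(1R,2S,3R)-3-(tert-butyldimethylsilyloxy)-5-oxo-2-[(E)-2-(trimethylsilyl)ethenyl]cyclopentyl]acetate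
Product: 7 prop-2-enyl 2-[(1R,5S)-2-oxo-5-[(E)-2-(trimethylsilyl)ethenyl]cyclopent-3-en-1-yl]acetate
Conditions: DBU, CH2Cl2, 0 °C
Reagents that add atoms: none
Why: E1cB β-elimination of the silyloxy group through the enolate on the unsubstituted α-carbon should give the cyclopentenone, with the substituted α-centre staying trans (thermodynamic) and short contact at 0 °C limiting γ-deprotonation.

Step 3
Reactants: 7 prop-2-enyl 2-[(1R,5S)-2-oxo-5-[(E)-2-(trimethylsilyl)ethenyl]cyclopent-3-en-1-yl]acetate
Product: 8 prop-2-enyl 2-[(1R,2S)-5-oxo-2-[(E)-2-(trimethylsilyl)ethenyl]cyclopentyl]acetate (trans)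
Conditions: [(Ph3P)CuH]6 (5 mol %), Ph2SiH2, t-BuOH, PhMe, rt
Reagents that add atoms: none
Why: Copper hydride conjugate reduction should be chemoselective for the enone over the allyl ester and the alkenylsilane, and creates no stereocentre.

Step 4
Reactants: 8 prop-2-enyl 2-[(1R,2S)-5-oxo-2-[(E)-2-(trimethylsilyl)ethenyl]cyclopentyl]acetate
Product: 9 prop-2-enyl 2-[(1R,2S,5E)-5-(hydroxyimino)-2-[(E)-2-(trimethylsilyl)ethenyl]cyclopentyl]acetate
Conditions: NH2OH·HCl, NaOAc, MeOH, rt
Reagents that add atoms: hydroxylamine hydrochloride, Cl.NO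
Why: Oxime formation, in which the hydroxyl group should settle anti to the substituted α-carbon (E), the geometry that lets that carbon migrate.

Step 5
Reactants: 9 prop-2-enyl 2-[(1R,2S,5E)-5-(hydroxyimino)-2-[(E)-2-(trimethylsilyl)ethenyl]cyclopentyl]acetate
Product: 11 prop-2-enyl 2-[(2R,3R)-6-oxo-3-[(E)-2-(trimethylsilyl)ethenyl]piperidin-2-yl]acetate (2,3-trans), via oxime tosylate 10 (not isolated)
Conditions: TsCl, K2CO3, acetone/H2O, 0 → 50 °C
Reagents that add atoms: water, O
Why: Beckmann rearrangement of the oxime tosylate formed in the flask: the anti, more substituted α-carbon migrates to nitrogen with retention, so the trans relationship of the two ring substituents is carried into the 5,6-disubstituted piperidin-2-one (ring B with C9 and C9a).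

Step 6
Reactants: 11 prop-2-enyl 2-[(2R,3R)-6-oxo-3-[(E)-2-(trimethylsilyl)ethenyl]piperidin-2-yl]acetate; 12 prop-2-enyl 2-methylprop-2-enoate (allyl methacrylate)
Product: 13 prop-2-enyl 2-methyl-3-[(2R,3R)-6-oxo-2-(2-oxo-2-prop-2-enoxyethyl)-3-[(E)-2-(trimethylsilyl)ethenyl]piperidin-1-yl]propanoate (epimers at the methyl-bearing carbon)
Conditions: 12 (5 equiv), Cs2CO3 (0.3 equiv), t-BuOH, 60 °C
Reagents that add atoms: none
Why: Base-catalysed aza-Michael addition of the lactam N–H to the methacrylate; the new methyl-bearing centre forms unselectively and is corrected in step 8 because it becomes α to the ketone.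

Step 7
Reactants: 13 prop-2-enyl 2-methyl-3-[(2R,3R)-6-oxo-2-(2-oxo-2-prop-2-enoxyethyl)-3-[(E)-2-(trimethylsilyl)ethenyl]piperidin-1-yl]propanoate
Product: 14 prop-2-enyl (9R,9aS)-3-methyl-2,6-dioxo-9-[(E)-2-(trimethylsilyl)ethenyl]quinolizidine-1-carboxylate (C1/C3 epimers and enol form)
Conditions: t-BuOK, THF, 0 °C; AcOH
Reagents that add atoms: none
Why: Dieckmann condensation: of the two possible six-membered closures only the one that leaves an enolisable β-keto ester (carboxylate on C1) is drawn to completion as its potassium enolate, so ring A forms with the ketone at C2 and the ester on C1.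

Step 8
Reactants: 14 prop-2-enyl (9R,9aS)-3-methyl-2,6-dioxo-9-[(E)-2-(trimethylsilyl)ethenyl]quinolizidine-1-carboxylate
Product: 15 (1R,3R,9R,9aS)-3-methyl-1-(prop-2-enyl)-9-[(E)-2-(trimethylsilyl)ethenyl]quinolizidine-2,6-dione
Conditions: Pd(PPh3)4 (5 mol %), THF, rt; then DBU (0.2 equiv), rt
Reagents that add atoms: none
Why: Tsuji decarboxylative allylation: zerovalent palladium ionises the allyl ester, loss of CO2 gives the palladium enolate at C1 and the allyl group is delivered there, after which DBU equilibrates both α-centres to the isomer with the C3 methyl equatorial and the C1 allyl axial (anti to H-9a).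

Step 9
Reactants: 15 (1R,3R,9R,9aS)-3-methyl-1-(prop-2-enyl)-9-[(E)-2-(trimethylsilyl)ethenyl]quinolizidine-2,6-dione
Product: 16 (1R,3R,9R,9aS)-9-[(E)-2-iodoethenyl]-3-methyl-1-(prop-2-enyl)quinolizidine-2,6-dione
Conditions: NIS, MeCN, 0 °C → rt
Reagents that add atoms: N-iodosuccinimide, O=C1CCC(=O)N1I
Why: Ipso iododesilylation of the (E)-alkenylsilane through the β-silyl cation should proceed with retention of geometry and faster than any attack on the unactivated terminal alkene.

Step 10
Reactants: 16 (1R,3R,9R,9aS)-9-[(E)-2-iodoethenyl]-3-methyl-1-(prop-2-enyl)quinolizidine-2,6-dione (two molecules)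
Product: 19 C2-symmetric 16-membered (E,E)-diene bis(keto-lactam) cyclodimer in which C9 of each unit is joined to C1 of the other by CH=CH–(CH2)3, via B-alkyl borane 17 (not isolated), via open-chain dimer 18 (not isolated)
Conditions: 9-BBN, THF, rt; then Pd(dppf)Cl2 (20 mol %), AsPh3, Cs2CO3, DMF/THF/H2O, 5 mM, 50 °C
Reagents that add atoms: none
Why: 9-BBN hydroborates only the terminal allyl C=C to give a primary B-alkyl borane; its base-activated borate transmetalates to the alkenylpalladium iodide formed by oxidative addition of zerovalent palladium to the (E)-iodoalkene, and reductive elimination forms the C(sp2)–C(sp3) bond, which is the B-alkyl Suzuki–Miyaura coupling, established in its intramolecular form as a macrocyclisation. The first coupling joins two molecules of 17 head to tail to give 18, and the second, now intramolecular, closes the 16-membered ring by reductive elimination from a 17-membered palladacycle, the new alkene lying in the ring. No stereocentre is created: the C2-symmetric, non-meso product follows from the single enantiomer of the monomer, and the E geometry is retained from the iodide. The selectivity needed is head-to-tail pairing and dimer rather than monomer or oligomer: borane and iodide can only pair with each other, closure of one unit onto itself would put an E double bond in an eight-membered ring (C9, C9a, C1 and five chain atoms) and is excluded, and moderate dilution favours ring closure of 18 over chain growth. The hindered ketone and the lactams should survive 9-BBN at room temperature, and any ketone that is reduced converges later because the carbonyls are reduced and reoxidised in steps 12 and 13.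

Step 11
Reactants: 19 C2-symmetric 16-membered (E,E)-diene bis(keto-lactam) cyclodimer
Product: 20 saturated macrocyclic bis(keto-lactam), the target carrying C6 and C6′ lactam carbonyls, (1R,3R,9S,9aS) in each unit
Conditions: H2 (1 atm), 10% Pd/C, EtOAc, rt
Reagents that add atoms: none
Why: Heterogeneous catalytic hydrogenation of the two disubstituted alkenes, with ketones and lactams inert and no stereocentre formed.

Step 12
Reactants: 20 saturated macrocyclic bis(keto-lactam)
Product: 21 macrocyclic bis(amino alcohol), the target with both C2 ketones as CH–OH (carbinol epimers)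
Conditions: LiAlH4, THF, reflux; H2O work-up
Reagents that add atoms: none
Why: Lithium aluminium hydride reduction should take both tertiary lactams to the amines and both ketones to carbinols, whose configuration is of no consequence.

Step 13
Reactants: 21 macrocyclic bis(amino alcohol)
Product: 22 target, the (1R,3R,9S,9aS;1′R,3′R,9′S,9a′S) bis(quinolizidin-2-one) macrocycle
Conditions: (COCl)2, DMSO, CH2Cl2, −78 °C; Et3N, −78 °C → rt
Reagents that add atoms: none
Why: Swern oxidation of the amino diol should return both ketones, tertiary amines being tolerated, with the α-centres set in step 8 and re-equilibrated to the same thermodynamic arrangement by the triethylamine present (or brief K2CO3 in MeOH) if needed.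

**Compound list**
1 | (4R)-4-(tert-butyldimethylsilyloxy)cyclopent-2-en-1-one | O=C1C[C@@H](O[Si](C)(C)C(C)(C)C)C=C1 | starting material
2 | (E)-(2-bromoethenyl)trimethylsilane | C[Si](C)(C)/C=C/Br | starting material
3 | prop-2-enyl bromoacetate | BrCC(=O)OCC=C | starting material
4 | (E)-[2-(trimethylsilyl)ethenyl]lithium | [Li]/C=C/[Si](C)(C)C | intermediate
5 | lithium dimethyl[(3S,4R)-4-(tert-butyldimethylsilyloxy)-3-[(E)-2-(trimethylsilyl)ethenyl]cyclopent-1-en-1-olato]zincate | [Li+].C[Zn-](C)OC1=C[C@@H](/C=C/[Si](C)(C)C)[C@H](O[Si](C)(C)C(C)(C)C)C1 | intermediate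
6 | prop-2-enyl 2-[(1R,2S,3R)-3-(tert-butyldimethylsilyloxy)-5-oxo-2-[(E)-2-(trimethylsilyl)ethenyl]cyclopentyl]acetate | O=C1C[C@@H](O[Si](C)(C)C(C)(C)C)[C@H](/C=C/[Si](C)(C)C)[C@H]1CC(=O)OCC=C | intermediate
7 | prop-2-enyl 2-[(1R,5S)-2-oxo-5-[(E)-2-(trimethylsilyl)ethenyl]cyclopent-3-en-1-yl]acetate | O=C1C=C[C@H](/C=C/[Si](C)(C)C)[C@H]1CC(=O)OCC=C | intermediate
8 | prop-2-enyl 2-[(1R,2S)-5-oxo-2-[(E)-2-(trimethylsilyl)ethenyl]cyclopentyl]acetate | O=C1CC[C@H](/C=C/[Si](C)(C)C)[C@H]1CC(=O)OCC=C | intermediate
9 | prop-2-enyl 2-[(1R,2S,5E)-5-(hydroxyimino)-2-[(E)-2-(trimethylsilyl)ethenyl]cyclopentyl]acetate | O/N=C1\CC[C@H](/C=C/[Si](C)(C)C)[C@H]1CC(=O)OCC=C | intermediate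
10 | O-(4-methylbenzenesulfonyl) derivative of oxime 9 | Cc1ccc(cc1)S(=O)(=O)O/N=C1\CC[C@H](/C=C/[Si](C)(C)C)[C@H]1CC(=O)OCC=C | intermediate
11 | prop-2-enyl 2-[(2R,3R)-6-oxo-3-[(E)-2-(trimethylsilyl)ethenyl]piperidin-2-yl]acetate | O=C1CC[C@H](/C=C/[Si](C)(C)C)[C@@H](CC(=O)OCC=C)N1 | intermediate
12 | prop-2-enyl 2-methylprop-2-enoate (allyl methacrylate) | CC(=C)C(=O)OCC=C | starting material
13 | prop-2-enyl 2-methyl-3-[(2R,3R)-6-oxo-2-(2-oxo-2-prop-2-enoxyethyl)-3-[(E)-2-(trimethylsilyl)ethenyl]piperidin-1-yl]propanoate (epimers at the methyl-bearing carbon) | O=C1CC[C@H](/C=C/[Si](C)(C)C)[C@@H](CC(=O)OCC=C)N1CC(C)C(=O)OCC=C | intermediate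
14 | prop-2-enyl (9R,9aS)-3-methyl-2,6-dioxo-9-[(E)-2-(trimethylsilyl)ethenyl]quinolizidine-1-carboxylate (C1/C3 epimers) | CC1CN2C(=O)CC[C@H](/C=C/[Si](C)(C)C)[C@H]2C(C(=O)OCC=C)C1=O | intermediate
15 | (1R,3R,9R,9aS)-3-methyl-1-(prop-2-enyl)-9-[(E)-2-(trimethylsilyl)ethenyl]quinolizidine-2,6-dione | C[C@@H]1CN2C(=O)CC[C@H](/C=C/[Si](C)(C)C)[C@H]2[C@@H](CC=C)C1=O | intermediate
16 | (1R,3R,9R,9aS)-9-[(E)-2-iodoethenyl]-3-methyl-1-(prop-2-enyl)quinolizidine-2,6-dione | C[C@@H]1CN2C(=O)CC[C@H](/C=C/I)[C@H]2[C@@H](CC=C)C1=O | intermediate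
17 | (1R,3R,9R,9aS)-1-[3-(9-borabicyclo[3.3.1]nonan-9-yl)propyl]-9-[(E)-2-iodoethenyl]-3-methylquinolizidine-2,6-dione | C[C@@H]1CN2C(=O)CC[C@H](/C=C/I)[C@H]2[C@@H](CCCB3C4CCCC3CCC4)C1=O | intermediate
18 | open-chain head-to-tail dimer: one C9–CH=CH–(CH2)3–C1′ bridge formed, borylpropyl on C1 of the first unit, (E)-2-iodoethenyl on C9′ of the second | C[C@@H]1CN2C(=O)CC[C@H](/C=C/CCC[C@H]3C(=O)[C@H](C)CN4C(=O)CC[C@H](/C=C/I)[C@@H]34)[C@H]2[C@@H](CCCB5C6CCCC5CCC6)C1=O | intermediate
19 | C2-symmetric 16-membered (E,E)-diene bis(keto-lactam) cyclodimer, (1R,3R,9R,9aS) in each unit | C[C@@H]1CN2C(=O)CC[C@H](/C=C/CCC[C@H]3C(=O)[C@H](C)CN4C(=O)CC[C@H](/C=C/CCC5)[C@@H]34)[C@H]2[C@@H]5C1=O | intermediate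
20 | saturated macrocyclic bis(keto-lactam), (1R,3R,9S,9aS) in each unit | C[C@@H]1CN2C(=O)CC[C@H](CCCCC[C@H]3C(=O)[C@H](C)CN4C(=O)CC[C@H](CCCCC5)[C@@H]34)[C@H]2[C@@H]5C1=O | intermediate
21 | macrocyclic bis(amino alcohol), carbinol epimers at C2 and C2′ | C[C@@H]1CN2CCC[C@H](CCCCC[C@H]3C(O)[C@H](C)CN4CCC[C@H](CCCCC5)[C@@H]34)[C@H]2[C@@H]5C1O | intermediate
22 | target, (1R,3R,9S,9aS;1′R,3′R,9′S,9a′S) bis(quinolizidin-2-one) macrocycle | C[C@@H]1CN2CCC[C@@H]3CCCCC[C@H]4C(=O)[C@H](C)CN5CCC[C@H](CCCCC[C@@H](C1=O)[C@H]32)[C@@H]45 | target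

**Summary**
Total step count: 13. Longest linear sequence: 13 steps (from 1).

Steps most likely to fail:

Step 10. What may go wrong: chain growth to linear and larger cyclic oligomers instead of ring closure of the dimer, and protodeboronation or β-hydride loss during the slow, dilute second coupling. Fallback (directed stepwise dimerisation, setting out from 15 and 16 and rejoining at 18 and then 19): 15 is hydroborated at its allyl group with 9-BBN, the alkenylsilane being inert, to give the B-alkyl borane F1. F1 is cross-coupled with the iodoalkene of 16 (Pd(dppf)Cl2, AsPh3, Cs2CO3, normal concentration) to give the open head-to-tail dimer F2, which carries one alkenylsilane and one allyl group. NIS converts F2 into the open-dimer iodoalkene F3. Hydroboration of the remaining allyl group of F3 gives 18, which is closed by the same intramolecular B-alkyl Suzuki–Miyaura reaction under high dilution to 19.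

Step 6. What may go wrong: slow and reversible addition of the hindered lactam nitrogen to the α-substituted acceptor, with anionic oligomerisation of the methacrylate. Fallback (setting out from 11, rejoining at 15): aza-Michael addition to the more reactive prop-2-enyl acrylate gives the desmethyl diester F4. Dieckmann condensation (t-BuOK) gives the desmethyl β-keto ester F5. Decarboxylative allylation with Pd(PPh3)4 gives the 1-allyl ketone F6. Kinetic deprotonation at the unsubstituted C3 (LDA, 1 equiv, −78 °C), methylation with MeI and DBU equilibration then give 15.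

Step 8. What may go wrong: loss of regiocontrol by enolate equilibration before allyl transfer (allylation at C3) and a second allylation. Fallback (setting out from 14, rejoining at 15): the soft β-keto ester enolate is C-allylated at C1 with allyl bromide and K2CO3 in acetone to give the quaternary allyl ester F7. Pd(OAc)2/PPh3 with HCO2H/Et3N then removes the allyl ester from F7 by deallylative decarboxylation, and DBU equilibration gives 15.

Further compounds
F1 | step 10 | (1R,3R,9R,9aS)-1-[3-(9-borabicyclo[3.3.1]nonan-9-yl)propyl]-3-methyl-9-[(E)-2-(trimethylsilyl)ethenyl]quinolizidine-2,6-dione | C[C@@H]1CN2C(=O)CC[C@H](/C=C/[Si](C)(C)C)[C@H]2[C@@H](CCCB3C4CCCC3CCC4)C1=O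
F2 | step 10 | open head-to-tail dimer with allyl on C1 of the first unit and (E)-2-(trimethylsilyl)ethenyl on C9′ of the second | C[C@@H]1CN2C(=O)CC[C@H](/C=C/CCC[C@H]3C(=O)[C@H](C)CN4C(=O)CC[C@H](/C=C/[Si](C)(C)C)[C@@H]34)[C@H]2[C@@H](CC=C)C1=O
F3 | step 10 | open head-to-tail dimer with allyl on C1 of the first unit and (E)-2-iodoethenyl on C9′ of the second | C[C@@H]1CN2C(=O)CC[C@H](/C=C/CCC[C@H]3C(=O)[C@H](C)CN4C(=O)CC[C@H](/C=C/I)[C@@H]34)[C@H]2[C@@H](CC=C)C1=O
F4 | step 6 | prop-2-enyl 3-[(2R,3R)-6-oxo-2-(2-oxo-2-prop-2-enoxyethyl)-3-[(E)-2-(trimethylsilyl)ethenyl]piperidin-1-yl]propanoate | O=C1CC[C@H](/C=C/[Si](C)(C)C)[C@@H](CC(=O)OCC=C)N1CCC(=O)OCC=C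
F5 | step 6 | prop-2-enyl (9R,9aS)-2,6-dioxo-9-[(E)-2-(trimethylsilyl)ethenyl]quinolizidine-1-carboxylate | O=C1CCN2C(=O)CC[C@H](/C=C/[Si](C)(C)C)[C@H]2C1C(=O)OCC=C
F6 | step 6 | (1R,9R,9aS)-1-(prop-2-enyl)-9-[(E)-2-(trimethylsilyl)ethenyl]quinolizidine-2,6-dione | O=C1CCN2C(=O)CC[C@H](/C=C/[Si](C)(C)C)[C@H]2[C@H]1CC=C
F7 | step 8 | prop-2-enyl (9R,9aS)-3-methyl-2,6-dioxo-1-(prop-2-enyl)-9-[(E)-2-(trimethylsilyl)ethenyl]quinolizidine-1-carboxylate | CC1CN2C(=O)CC[C@H](/C=C/[Si](C)(C)C)[C@H]2C(CC=C)(C(=O)OCC=C)C1=O
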